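## Structural features

The target is built on a cyclohex-2-en-1-one ring, numbered here C1 = C=O, C2 = C–N, C3 = CH=, C4 = carbinol carbon, C5/C6 = oxirane carbons (C6 next to C1). It carries an enamide nitrogen at C2, a tertiary hydroxyl at C4 and a cis-fused oxirane across C5–C6. Two polyene amides are attached: a (2E,4E)-5-cyclohexylpenta-2,4-dienoyl group on the C2 nitrogen, and an (E,E,E)-hepta-2,4,6-trienamide chain that starts at C4 and ends as the amide of 2-amino-3-hydroxycyclopent-2-en-1-one, an enolised 1,3-dione. The three stereocentres C4 (R), C5 (S) and C6 (R) are contiguous; the C4 hydroxyl and the oxirane oxygen lie on the same ring face and the triene on the other. Fragile groups are the α,β-epoxy ketone (base, nucleophiles, reductants), the doubly allylic tertiary alcohol (ionisation), the enamide, the acidic enol of the five-membered ring and both light- and acid-sensitive polyenes. The real difficulty is the six-membered ring: a C–N bond on the α-carbon of an enone, flanked by a quaternary carbinol and an oxirane whose configurations must be fixed relative to each other and absolutely. The key step exploits a hidden mirror plane through C1 and C4: the C2(N)=C3 enaminone is the eliminated, ring-opened form of a C2–C3 oxirane, and with that oxirane restored syn to the C4 hydroxyl the ring becomes a meso 2,3:5,6-diepoxy-4-hydroxycyclohexanone in which C2 and C6 are enantiotopic. Choosing which oxirane is opened by nitrogen therefore fixes C4, C5 and C6 together and forms the C2–N bond in the same event.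

## Logic of the disconnections

**28 to 27 and 13.** The bond cut is the C(sp2)–C(sp2) single bond between the second and third carbon of the triene, counted from C4. This removes the longest polyene and the acidic enol in the last step and leaves two fragments of similar size. The forward step must couple at room temperature with retention of both alkene geometries and without touching the epoxy enone.

**27 to 24 and 5.** The amide C(=O)–N bond is cut; nitrogen stays on C2 as an azide. The acyl chain is then added to a ring that already holds all three stereocentres. The forward step needs a reduction of a vinyl azide that spares oxirane, enone and C–Sn bond, and N- over O-acylation.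

**24 to 22.** No skeletal bond is cut; the C2=C3 bond is read as the result of losing the C3 oxygen and the C2 hydrogen. C2 and C3 become sp3 carbons carrying N and O trans, the signature of an opened oxirane. The forward step needs β-elimination to be faster than loss of N2 from the α-azido ketone.

**22 to 20 (key).** The C2–N bond is cut and the C3 oxygen is closed back onto C2. This is the largest gain: 22 has five stereocentres and a nitrogen, whereas 20 is achiral, nitrogen-free and mirror-symmetric through C1 and C4. The forward step needs a chiral catalyst that delivers azide to C2 and not to the enantiotopic C6, to Cα and not Cβ, and only once.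

**20 to 18.** The four C–O bonds of the two oxiranes are cut. All sp3 stereo-elements vanish; 18 is a flat, achiral cross-conjugated dienone. Both nucleophilic epoxidations must occur on the face of the C4 hydroxyl.

**18 to 17, then to 14 and 15.** After the C1 carbonyl is masked as its dimethyl ketal, the C4–C(alkenyl) bond is cut. 15 is a commercial dienone with one of two para carbonyls already masked; 14 delivers the two-carbon E-alkenyl unit with tin in place. The forward steps need 1,2-addition, and a ketal hydrolysis that neither removes tin nor ionises the doubly allylic alcohol.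

**13 to 11 and 8; 11 to 10 to 9; 8 to 7 to 6.** The amide C–N bond of the lower fragment is cut; the acid goes back through an aldehyde oxidation level to the five-carbon salt 9, and the amine goes back through an oxime to 6. The coupling must acylate nitrogen and not the enol oxygen.

**5 to 4 to 3, then to 1 and 2.** The C4=C5 double bond of the upper chain is cut (vinylogous olefination); the forward step must give the 4E alkene.

## Other disconnections considered

**Alternative 1:** Cut: the C4–C(alkenyl) bond of 27, on a ring that already holds nitrogen and the oxirane. Forward: oxidation of an anilide gives amido quinone monoketal A1; asymmetric phase-transfer nucleophilic epoxidation gives epoxide A2; the key step is addition of 16 to the C4 ketone of A2 anti to the oxirane, then ketal hydrolysis to 27. This is the route that comes to mind first. Grounds against it: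
- The three stereocentres are set in two unrelated events: C5/C6 by ion pairing of a flat dienone with a chiral cation, C4 by substrate control.
- The amide N–H of A2 consumes an equivalent of the organolithium next to a base-sensitive epoxy ketone.
- The latent mirror symmetry of the ring is not used.

It is kept as the fallback for the key step.

**Alternative 2:** Cut: the C4–O bond, so that the ring goes back to an arene. Forward key step: catalytic enantioselective para-hydroxylative dearomatisation (chiral aryl-λ3-iodane, water as nucleophile) of amidophenol A3, which carries both chains, to p-quinol A4, then hydroxyl-directed epoxidation of C5=C6. Grounds against it: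
- The para substituent of A3 is a trienyl group, so the oxidised intermediate is an extended quinone methide with positive charge spread along the chain. Water is expected to add at chain carbons at least as readily as at C4.
- The oxidant also meets two electron-rich polyenes and an enol.
- Only C4 would be set by the catalyst, at a site remote from iodine; C5/C6 would depend on a second selective step.

**Alternative 3:** Cut: the C5–O and C6–O bonds first, with nitrogen added afterwards. Forward key step: catalytic enantioselective desymmetrising mono-epoxidation of a prochiral p-quinol, for example silylalkyne A5 to epoxide A6 (chiral primary-amine salt/H2O2 or a tartrate-modified metal peroxide). α-Iodination then gives A7, and copper-catalysed amidation with primary amide A8 installs the nitrogen. Grounds against it: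
- The catalyst's facial preference at Cβ and the substrate's preference for attack syn to OH must agree, or diastereomers result.
- Nitrogen must come in by electrophilic iodination and a hot copper coupling. This excludes a vinylstannane at C4 and forces a silylalkyne that must be unmasked and hydrostannylated on the finished epoxy enone, at least three more steps.
- The mild way to put nitrogen on C2, a second epoxidation and opening, would pass through a meso diepoxide and erase the chirality just created.

The chosen plan starts from that last observation: both epoxidations use no chiral reagent, and the C–N bond formation carries the asymmetric induction.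

Key step: step 12

Remark (assumption): the (R,R)-antipode of the (salen)Cr(III) catalyst is written in step 12. The sense of induction on this substrate class is not known; if it proves opposite, the (S,S)-antipode is used with no other change.

## Route

Step 1
Reactants: 1 cyclohexanecarbaldehyde; 2 triethyl (E)-4-phosphonocrotonate
Product: 3 ethyl (2E,4E)-5-cyclohexylpenta-2,4-dienoate
Conditions: LiHMDS, THF, −78 °C → rt
Reagents that add atoms: none
Why: Vinylogous Horner–Wadsworth–Emmons olefination; the stabilised allylic phosphonate anion reacts at its γ-carbon and should give the new C4=C5 bond E under thermodynamic control, the 2E geometry coming from the reagent.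

Step 2
Reactants: 3 ethyl (2E,4E)-5-cyclohexylpenta-2,4-dienoate
Product: 4 (2E,4E)-5-cyclohexylpenta-2,4-dienoic acid
Conditions: LiOH, THF/H2O, rt; then 1 M HCl
Reagents that add atoms: lithium hydroxide, [Li+].[OH-]
Why: Ester saponification; crystallisation of the acid should remove any minor 4Z isomer.

Step 3
Reactants: 4 (2E,4E)-5-cyclohexylpenta-2,4-dienoic acid
Product: 5 (2E,4E)-5-cyclohexylpenta-2,4-dienoyl chloride
Conditions: (COCl)2, DMF (cat.), CH2Cl2, 0 °C → rt; evaporate
Reagents that add atoms: oxalyl chloride, O=C(Cl)C(Cl)=O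
Why: Vilsmeier-type activation of the acid under neutral conditions that do not isomerise the diene; the chloride is used crude.

Step 4
Reactants: 6 cyclopentane-1,3-dione
Product: 7 2-(hydroxyimino)cyclopentane-1,3-dione
Conditions: NaNO2, aq. HCl, 0 °C
Reagents that add atoms: sodium nitrite, [Na+].[O-]N=O
Why: C-Nitrosation of the enol at C2 followed by tautomerisation to the oxime, the standard entry to 2-amino-1,3-diones.

Step 5
Reactants: 7 2-(hydroxyimino)cyclopentane-1,3-dione
Product: 8 2-amino-3-hydroxycyclopent-2-en-1-one hydrochloride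
Conditions: H2 (1 atm), 10% Pd/C, HCl, EtOH, rt
Reagents that add atoms: hydrogen chloride, Cl
Why: Catalytic hydrogenation of the oxime (N–O hydrogenolysis and C=N reduction); trapping as the hydrochloride should prevent self-condensation of the α-amino dione.

Step 6
Reactants: 9 glutaconaldehyde potassium salt
Product: 10 (2E,4E)-5-bromopenta-2,4-dienal
Conditions: PPh3, Br2, CH2Cl2, 0 °C; then 9, rt
Reagents that add atoms: bromine, BrBr
Why: The enolate oxygen is activated as a vinyloxyphosphonium ion and replaced by bromide in an addition–elimination on the vinylogous acyl system; the all-E dienal is the thermodynamic product.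

Step 7
Reactants: 10 (2E,4E)-5-bromopenta-2,4-dienal
Product: 11 (2E,4E)-5-bromopenta-2,4-dienoic acid
Conditions: NaClO2, NaH2PO4, 2-methylbut-2-ene, t-BuOH/H2O, 0 °C → rt
Reagents that add atoms: sodium chlorite, [Na+].[O-]Cl=O
Why: Pinnick oxidation; chlorous acid oxidises only the aldehyde and the alkene scavenger removes HOCl before it can add to the bromodiene.

Step 8
Reactants: 11 (2E,4E)-5-bromopenta-2,4-dienoic acid; 8 2-amino-3-hydroxycyclopent-2-en-1-one hydrochloride
Product: 13 (2E,4E)-5-bromo-N-(2-hydroxy-5-oxocyclopent-1-en-1-yl)penta-2,4-dienamide, via acid chloride 12 (not isolated)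
Conditions: (COCl)2, DMF (cat.), CH2Cl2, 0 °C, evaporate; then 8, Et3N, CH2Cl2, 0 °C → rt
Reagents that add atoms: none
Why: Amide formation through the acid chloride; any enol ester formed at oxygen should transfer its acyl group to the neighbouring nitrogen, so the N-acyl vinylogous acid is the expected product.

Step 9
Reactants: 14 (E)-1,2-bis(tributylstannyl)ethene; 15 4,4-dimethoxycyclohexa-2,5-dien-1-one
Product: 17 4,4-dimethoxy-1-[(E)-2-(tributylstannyl)ethenyl]cyclohexa-2,5-dien-1-ol, via vinyllithium 16 (not isolated)
Conditions: n-BuLi (1.0 equiv), THF, −78 °C; then 15, −78 °C; H2O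
Reagents that add atoms: none
Why: Tin–lithium exchange on one C–Sn bond with retention of the E geometry, then 1,2-addition of the alkenyllithium to the only carbonyl of the quinone monoketal; the product is achiral.

Step 10
Reactants: 17 4,4-dimethoxy-1-[(E)-2-(tributylstannyl)ethenyl]cyclohexa-2,5-dien-1-ol
Product: 18 4-hydroxy-4-[(E)-2-(tributylstannyl)ethenyl]cyclohexa-2,5-dien-1-one
Conditions: montmorillonite K10, wet CH2Cl2, rt
Reagents that add atoms: water, O
Why: Ketal hydrolysis through the cross-conjugated oxocarbenium ion; the mild solid acid is chosen to spare the vinylstannane and the doubly allylic tertiary alcohol.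

Step 11
Reactants: 18 4-hydroxy-4-[(E)-2-(tributylstannyl)ethenyl]cyclohexa-2,5-dien-1-one
Product: 20 (2S,3R,4s,5S,6R)-2,3:5,6-diepoxy-4-hydroxy-4-[(E)-2-(tributylstannyl)ethenyl]cyclohexan-1-one (meso, both oxiranes syn to OH), via monoepoxide 19 (not isolated)
Conditions: t-BuOOH (anhydrous, 3 equiv), Triton B (cat.), THF, 0 °C → rt
Reagents that add atoms: tert-butyl hydroperoxide, CC(C)(C)OO
Why: Twofold Weitz–Scheffer epoxidation; in 4-oxygenated cyclohexadienones the peroxide anion adds on the face of the C4 oxygen (hydrogen bond to the hydroxyl and electrostatic bias of the C4–O bond), so both oxiranes should form syn to the hydroxyl and give the meso diepoxide. The vinylstannane is not a Michael acceptor and should be left alone.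

Step 12
Reactants: 20 (2S,3R,4s,5S,6R)-2,3:5,6-diepoxy-4-hydroxy-4-[(E)-2-(tributylstannyl)ethenyl]cyclohexan-1-one
Product: 22 (2R,3R,4R,5S,6R)-2-azido-5,6-epoxy-3,4-dihydroxy-4-[(E)-2-(tributylstannyl)ethenyl]cyclohexan-1-one, via silyl ether 21 (not isolated)
Conditions: (R,R)-N,N′-bis(3,5-di-tert-butylsalicylidene)-1,2-cyclohexanediaminochromium(III) chloride (5 mol %), TMSN3 (1.1 equiv), Et2O, 0 °C → rt; then MeOH, citric acid (cat.), 0 °C
Reagents that add atoms: azidotrimethylsilane, C[Si](C)(C)N=[N+]=[N-]
Why: Proposed new method: enantiotopic-group-selective azidolysis of a meso bis(α,β-epoxy) ketone; the closest known reaction types are the (salen)Cr(III)-catalysed opening of meso epoxides by TMSN3 and the Cα-selective opening of α,β-epoxy ketones by azide, amines and thiolates that leads to α-substituted enones. Mechanism: the Cr–N3 species forms from the chloride and TMSN3, one Cr centre binds an oxirane oxygen as a Lewis acid, a second delivers azide in an SN2 attack anti to the C–O bond, and the Cr alkoxide is silylated by TMSN3 to give 21 and return Cr–N3. Within each oxirane the site is fixed by the substrate: C3 and C5 are neopentyl-like next to the fully substituted C4, whereas C2 and C6 are secondary and activated by the adjacent C=O, so the catalyst only has to choose between C2 and C6. These two carbons are mirror images of each other (S and R), which is the situation of the two carbons of a simple meso epoxide that this catalyst class distinguishes. Attack at C2 with inversion gives the trans 2-azido-3-silyloxy arrangement; these two centres are temporary, and the choice of C2 over C6 is what turns the pseudo-asymmetric C4 and the surviving C5–C6 oxirane into the (4R,5S,6R) array of 22 and of the target. No ring is closed; one oxirane is opened and the other must survive, which is helped by the remaining oxirane being the mismatched one for the catalyst and by the use of only 1.1 equiv of azide. The minor enantiomer of 21 still holds the matched oxirane and should be consumed faster by a second opening, which should raise the enantiomeric purity of 22 at some cost in material. Mild methanolysis cleaves the secondary silyl ether, and any silyl group picked up by the tertiary hydroxyl, without touching the oxirane or the vinylstannane.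

Step 13
Reactants: 22 (2R,3R,4R,5S,6R)-2-azido-5,6-epoxy-3,4-dihydroxy-4-[(E)-2-(tributylstannyl)ethenyl]cyclohexan-1-one
Product: 24 (4S,5S,6R)-2-azido-5,6-epoxy-4-hydroxy-4-[(E)-2-(tributylstannyl)ethenyl]cyclohex-2-en-1-one, via mesylate 23 (not isolated)
Conditions: MsCl, Et3N, CH2Cl2, −20 → 0 °C
Reagents that add atoms: none
Why: Selective sulfonylation of the secondary C3 hydroxyl (the tertiary one is inert) and E1cB loss of mesylate through the C1/C2 enolate, the standard route from α-azido-β-hydroxy ketones to α-azido enones. C2 and C3 lose their stereo-information and C4–C6 are untouched; the change of the C4 descriptor to S is only a change of CIP ranking.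

Step 14
Reactants: 24 (4S,5S,6R)-2-azido-5,6-epoxy-4-hydroxy-4-[(E)-2-(tributylstannyl)ethenyl]cyclohex-2-en-1-one; 5 (2E,4E)-5-cyclohexylpenta-2,4-dienoyl chloride
Product: 27 (4S,5S,6R)-2-[(2E,4E)-5-cyclohexylpenta-2,4-dienamido]-5,6-epoxy-4-hydroxy-4-[(E)-2-(tributylstannyl)ethenyl]cyclohex-2-en-1-one, via iminophosphorane 25 (not isolated), via aminoenone 26 (not isolated)
Conditions: PMe3, THF, −20 → 0 °C; H2O, rt; evaporate (PhMe); then 5, pyridine, CH2Cl2, −20 → 0 °C
Reagents that add atoms: none
Why: Staudinger reduction (phosphazide, loss of N2, hydrolysis of the P=N bond) should give the 2-aminoenone, which is acylated at once on nitrogen. The hindered tertiary hydroxyl should not compete without an acyl-transfer catalyst, and neither reagent touches the oxirane or the C–Sn bond.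

Step 15
Reactants: 27 (4S,5S,6R)-2-[(2E,4E)-5-cyclohexylpenta-2,4-dienamido]-5,6-epoxy-4-hydroxy-4-[(E)-2-(tributylstannyl)ethenyl]cyclohex-2-en-1-one; 13 (2E,4E)-5-bromo-N-(2-hydroxy-5-oxocyclopent-1-en-1-yl)penta-2,4-dienamide
Product: 28 (4R,5S,6R)-2-[(2E,4E)-5-cyclohexylpenta-2,4-dienamido]-5,6-epoxy-4-hydroxy-4-[(1E,3E,5E)-7-[(2-hydroxy-5-oxocyclopent-1-en-1-yl)amino]-7-oxohepta-1,3,5-trien-1-yl]cyclohex-2-en-1-one (target)
Conditions: Pd2(dba)3 (5 mol %), AsPh3 (20 mol %), DMF, rt, dark
Reagents that add atoms: none
Why: Stille coupling of an alkenylstannane with an alkenyl bromide proceeds with retention at both partners and should give the E,E,E-triene. The neutral room-temperature conditions should be tolerated by the epoxy enone, the free hydroxyl and the enol; the change of the C4 descriptor from S to R is again only a change of CIP ranking.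

## Compound list

1 | cyclohexanecarbaldehyde | O=CC1CCCCC1 | starting material
2 | triethyl (E)-4-phosphonocrotonate [ethyl (2E)-4-(diethoxyphosphoryl)but-2-enoate] | CCOC(=O)/C=C/CP(=O)(OCC)OCC | starting material
3 | ethyl (2E,4E)-5-cyclohexylpenta-2,4-dienoate | CCOC(=O)/C=C/C=C/C1CCCCC1 | intermediate
4 | (2E,4E)-5-cyclohexylpenta-2,4-dienoic acid | OC(=O)/C=C/C=C/C1CCCCC1 | intermediate
5 | (2E,4E)-5-cyclohexylpenta-2,4-dienoyl chloride | O=C(Cl)/C=C/C=C/C1CCCCC1 | intermediate
6 | cyclopentane-1,3-dione | O=C1CCC(=O)C1 | starting material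
7 | 2-(hydroxyimino)cyclopentane-1,3-dione | O=C1CCC(=O)C1=NO | intermediate
8 | 2-amino-3-hydroxycyclopent-2-en-1-one hydrochloride | NC1=C(O)CCC1=O.Cl | intermediate
9 | glutaconaldehyde potassium salt [potassium (1E,3E)-5-oxopenta-1,3-dien-1-olate] | [K+].[O-]/C=C/C=C/C=O | starting material
10 | (2E,4E)-5-bromopenta-2,4-dienal | O=C/C=C/C=C/Br | intermediate
11 | (2E,4E)-5-bromopenta-2,4-dienoic acid | OC(=O)/C=C/C=C/Br | intermediate
12 | (2E,4E)-5-bromopenta-2,4-dienoyl chloride | O=C(Cl)/C=C/C=C/Br | intermediate (not isolated)
13 | (2E,4E)-5-bromo-N-(2-hydroxy-5-oxocyclopent-1-en-1-yl)penta-2,4-dienamide | O=C(/C=C/C=C/Br)NC1=C(O)CCC1=O | intermediate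
14 | (E)-1,2-bis(tributylstannyl)ethene | CCCC[Sn](CCCC)(CCCC)/C=C/[Sn](CCCC)(CCCC)CCCC | starting material
15 | 4,4-dimethoxycyclohexa-2,5-dien-1-one | COC1(OC)C=CC(=O)C=C1 | starting material
16 | (E)-2-(tributylstannyl)ethenyllithium | [Li]/C=C/[Sn](CCCC)(CCCC)CCCC | intermediate (not isolated)
17 | 4,4-dimethoxy-1-[(E)-2-(tributylstannyl)ethenyl]cyclohexa-2,5-dien-1-ol | COC1(OC)C=CC(O)(/C=C/[Sn](CCCC)(CCCC)CCCC)C=C1 | intermediate
18 | 4-hydroxy-4-[(E)-2-(tributylstannyl)ethenyl]cyclohexa-2,5-dien-1-one | O=C1C=CC(O)(/C=C/[Sn](CCCC)(CCCC)CCCC)C=C1 | intermediate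
19 | rac-(4S,5S,6R)-5,6-epoxy-4-hydroxy-4-[(E)-2-(tributylstannyl)ethenyl]cyclohex-2-en-1-one (racemate, one enantiomer written; oxirane syn to OH) | O=C1C=C[C@](O)(/C=C/[Sn](CCCC)(CCCC)CCCC)[C@H]2O[C@@H]12 | intermediate (not isolated)
20 | (2S,3R,4s,5S,6R)-2,3:5,6-diepoxy-4-hydroxy-4-[(E)-2-(tributylstannyl)ethenyl]cyclohexan-1-one (meso; both oxiranes syn to OH) | O=C1[C@H]2O[C@H]2[C@](O)(/C=C/[Sn](CCCC)(CCCC)CCCC)[C@H]2O[C@@H]12 | intermediate
21 | (2R,3R,4S,5S,6R)-2-azido-5,6-epoxy-4-hydroxy-4-[(E)-2-(tributylstannyl)ethenyl]-3-(trimethylsilyloxy)cyclohexan-1-one | O=C1[C@H](N=[N+]=[N-])[C@@H](O[Si](C)(C)C)[C@](O)(/C=C/[Sn](CCCC)(CCCC)CCCC)[C@H]2O[C@@H]12 | intermediate (not isolated)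
22 | (2R,3R,4R,5S,6R)-2-azido-5,6-epoxy-3,4-dihydroxy-4-[(E)-2-(tributylstannyl)ethenyl]cyclohexan-1-one | O=C1[C@H](N=[N+]=[N-])[C@@H](O)[C@](O)(/C=C/[Sn](CCCC)(CCCC)CCCC)[C@H]2O[C@@H]12 | intermediate
23 | (2R,3R,4S,5S,6R)-2-azido-5,6-epoxy-4-hydroxy-3-(methanesulfonyloxy)-4-[(E)-2-(tributylstannyl)ethenyl]cyclohexan-1-one | O=C1[C@H](N=[N+]=[N-])[C@@H](OS(C)(=O)=O)[C@](O)(/C=C/[Sn](CCCC)(CCCC)CCCC)[C@H]2O[C@@H]12 | intermediate (not isolated)
24 | (4S,5S,6R)-2-azido-5,6-epoxy-4-hydroxy-4-[(E)-2-(tributylstannyl)ethenyl]cyclohex-2-en-1-one | [N-]=[N+]=NC1=C[C@](O)(/C=C/[Sn](CCCC)(CCCC)CCCC)[C@H]2O[C@H]2C1=O | intermediate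
25 | (4S,5S,6R)-5,6-epoxy-4-hydroxy-4-[(E)-2-(tributylstannyl)ethenyl]-2-[(trimethyl-λ5-phosphanylidene)amino]cyclohex-2-en-1-one | CP(C)(C)=NC1=C[C@](O)(/C=C/[Sn](CCCC)(CCCC)CCCC)[C@H]2O[C@H]2C1=O | intermediate (not isolated)
26 | (4S,5S,6R)-2-amino-5,6-epoxy-4-hydroxy-4-[(E)-2-(tributylstannyl)ethenyl]cyclohex-2-en-1-one | NC1=C[C@](O)(/C=C/[Sn](CCCC)(CCCC)CCCC)[C@H]2O[C@H]2C1=O | intermediate (not isolated)
27 | (4S,5S,6R)-2-[(2E,4E)-5-cyclohexylpenta-2,4-dienamido]-5,6-epoxy-4-hydroxy-4-[(E)-2-(tributylstannyl)ethenyl]cyclohex-2-en-1-one | O=C(/C=C/C=C/C1CCCCC1)NC1=C[C@](O)(/C=C/[Sn](CCCC)(CCCC)CCCC)[C@H]2O[C@H]2C1=O | intermediate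
28 | (4R,5S,6R)-2-[(2E,4E)-5-cyclohexylpenta-2,4-dienamido]-5,6-epoxy-4-hydroxy-4-[(1E,3E,5E)-7-[(2-hydroxy-5-oxocyclopent-1-en-1-yl)amino]-7-oxohepta-1,3,5-trien-1-yl]cyclohex-2-en-1-one | O=C(/C=C/C=C/C1CCCCC1)NC1=C[C@](O)(/C=C/C=C/C=C/C(=O)NC2=C(O)CCC2=O)[C@H]2O[C@H]2C1=O | target

## Step count and least certain steps

Total step count: 15. Longest linear sequence: 7 steps (steps 9–15, from 14 and 15 to 28).

**Step 12 (key step, Proposed new method).** Most likely to go wrong:
- Weak or wrong-sense discrimination between the two oxiranes, because the ketone and the tertiary hydroxyl offer competing binding sites for chromium and the oxiranes are electron-poor ligands.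
- Attack at Cβ, or Lewis-acid-induced acyl migration of the epoxy ketone (Meinwald-type ring contraction).
- Slow catalysed opening, because the C4 alkenyl group sits 1,3 to C2 on the face of attack, so that an unselective background reaction gains weight.

Fallback with known chemistry, setting out from 5 (with 16 generated from 14 as in step 9) and returning at 27: 2,5-dimethoxyaniline F1 is acylated with 5 to give anilide F2. Oxidation with PhI(OAc)2 in methanol and aqueous work-up gives amido quinone monoketal F3. Nucleophilic epoxidation of its unsubstituted enone double bond under asymmetric phase-transfer conditions (t-BuOOH, NaOH, cinchona-derived quaternary ammonium salt, toluene) gives epoxy ketal F4. Excess 16 adds to the ketone anti to the oxirane to give carbinol F5, and hydrolysis on K10 gives 27. Nitrogen is then in place before the stereocentres and the C4–C bond is formed last; steps 9–14 are not used.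

**Step 11.** Most likely to go wrong: loss of facial control in the second epoxidation, since the first oxirane adds its own steric and dipolar bias; base-induced degradation of the dienone; attack of peroxide at tin. Fallback, setting out from 15 and returning at 20: the oxiranes are made before the C4–C bond. Twofold nucleophilic epoxidation of 15 (H2O2, NaOH) gives cis-diepoxy ketal F6, separated from any trans diastereomer. 16 adds to the ketone from the face opposite both oxirane oxygens to give carbinol F7, and hydrolysis on K10 gives 20.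

**Step 13.** Most likely to go wrong: loss of N2 from the enolate of the α-azido ketone instead of β-elimination; retro-aldol cleavage of the C2–C3 bond; conversion of the vinyl azide to an azirine on warming. Fallback, setting out from 22 and returning at 27 (24 is bypassed): no azide is left next to an enolate. The azide of 22 is reduced (PMe3, wet THF) to amino diol F8, which is acylated as it forms with 5 (NaHCO3, two-phase Schotten–Baumann conditions) to hydroxy amide F9. MsCl/Et3N then gives mesylate F10, which eliminates in the manner of a dehydroamino acid synthesis to 27.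

**Step 14.** Most likely to go wrong: slow hydrolysis of the conjugated N-alkenyl iminophosphorane 25; self-condensation of 26 before acylation; reversible conjugate addition of the phosphine to the enone. Fallback, setting out from 24 and 5 and returning at 27: the amide is formed without a free amine. 5 is converted with NaSH into thioacid F11, which reacts with 24 (2,6-lutidine, MeOH, rt) in a thioacid–azide amidation that loses N2 and sulfur to give 27.

**Step 15.** Most likely to go wrong: protodestannylation or homocoupling of 27; E/Z isomerisation of the polyenes under palladium or light; palladium-induced opening of the oxirane. Fallback, setting out from 27 and returning at 28: the bond is formed by a Heck reaction. Iododestannylation of 27 (I2, CH2Cl2, 0 °C) gives alkenyl iodide F12. (2E)-Penta-2,4-dienoic acid F13 is coupled with 8 (EDC, Et3N) to give dienamide F14. Heck coupling of F12 at the terminal CH2 of F14 (Pd(OAc)2, Bu4NCl, NaHCO3, DMF, rt) gives 28.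

## Further compounds

F1 | step 12 | 2,5-dimethoxyaniline | COc1ccc(OC)c(N)c1
F2 | step 12 | (2E,4E)-5-cyclohexyl-N-(2,5-dimethoxyphenyl)penta-2,4-dienamide | COc1ccc(OC)c(NC(=O)/C=C/C=C/C2CCCCC2)c1
F3 | step 12 | 3-[(2E,4E)-5-cyclohexylpenta-2,4-dienamido]-4,4-dimethoxycyclohexa-2,5-dien-1-one | O=C(/C=C/C=C/C1CCCCC1)NC1=CC(=O)C=CC1(OC)OC
F4 | step 12 | (5R,6S)-3-[(2E,4E)-5-cyclohexylpenta-2,4-dienamido]-5,6-epoxy-4,4-dimethoxycyclohex-2-en-1-one | O=C(/C=C/C=C/C1CCCCC1)NC1=CC(=O)[C@H]2O[C@H]2C1(OC)OC
F5 | step 12 | (1S,5R,6S)-3-[(2E,4E)-5-cyclohexylpenta-2,4-dienamido]-5,6-epoxy-4,4-dimethoxy-1-[(E)-2-(tributylstannyl)ethenyl]cyclohex-2-en-1-ol (C1 dimethyl ketal of 27) | O=C(/C=C/C=C/C1CCCCC1)NC1=C[C@](O)(/C=C/[Sn](CCCC)(CCCC)CCCC)[C@H]2O[C@H]2C1(OC)OC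
F6 | step 11 | (2S,3R,5S,6R)-2,3:5,6-diepoxy-4,4-dimethoxycyclohexan-1-one (meso, cis-diepoxide) | O=C1[C@H]2O[C@H]2C(OC)(OC)[C@H]2O[C@@H]12
F7 | step 11 | (1s,2R,3S,5R,6S)-2,3:5,6-diepoxy-4,4-dimethoxy-1-[(E)-2-(tributylstannyl)ethenyl]cyclohexan-1-ol (meso; OH syn to both oxiranes) | COC1(OC)[C@H]2O[C@H]2[C@](O)(/C=C/[Sn](CCCC)(CCCC)CCCC)[C@H]2O[C@@H]12
F8 | step 13 | (2R,3R,4R,5S,6R)-2-amino-5,6-epoxy-3,4-dihydroxy-4-[(E)-2-(tributylstannyl)ethenyl]cyclohexan-1-one | O=C1[C@H](N)[C@@H](O)[C@](O)(/C=C/[Sn](CCCC)(CCCC)CCCC)[C@H]2O[C@@H]12
F9 | step 13 | (2R,3R,4R,5S,6R)-2-[(2E,4E)-5-cyclohexylpenta-2,4-dienamido]-5,6-epoxy-3,4-dihydroxy-4-[(E)-2-(tributylstannyl)ethenyl]cyclohexan-1-one | O=C1[C@H](NC(=O)/C=C/C=C/C2CCCCC2)[C@@H](O)[C@](O)(/C=C/[Sn](CCCC)(CCCC)CCCC)[C@H]2O[C@@H]12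
F10 | step 13 | (2R,3R,4S,5S,6R)-2-[(2E,4E)-5-cyclohexylpenta-2,4-dienamido]-5,6-epoxy-4-hydroxy-3-(methanesulfonyloxy)-4-[(E)-2-(tributylstannyl)ethenyl]cyclohexan-1-one | O=C1[C@H](NC(=O)/C=C/C=C/C2CCCCC2)[C@@H](OS(C)(=O)=O)[C@](O)(/C=C/[Sn](CCCC)(CCCC)CCCC)[C@H]2O[C@@H]12
F11 | step 14 | (2E,4E)-5-cyclohexylpenta-2,4-dienethioic S-acid | O=C(S)/C=C/C=C/C1CCCCC1
F12 | step 15 | (4S,5S,6R)-2-[(2E,4E)-5-cyclohexylpenta-2,4-dienamido]-5,6-epoxy-4-hydroxy-4-[(E)-2-iodoethenyl]cyclohex-2-en-1-one | O=C(/C=C/C=C/C1CCCCC1)NC1=C[C@](O)(/C=C/I)[C@H]2O[C@H]2C1=O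
F13 | step 15 | (2E)-penta-2,4-dienoic acid | OC(=O)/C=C/C=C
F14 | step 15 | (2E)-N-(2-hydroxy-5-oxocyclopent-1-en-1-yl)penta-2,4-dienamide | O=C(/C=C/C=C)NC1=C(O)CCC1=O
A1 | alternative 1 | 3-[(2E,4E)-5-cyclohexylpenta-2,4-dienamido]-4,4-dimethoxycyclohexa-2,5-dien-1-one | O=C(/C=C/C=C/C1CCCCC1)NC1=CC(=O)C=CC1(OC)OC
A2 | alternative 1 | (5R,6S)-3-[(2E,4E)-5-cyclohexylpenta-2,4-dienamido]-5,6-epoxy-4,4-dimethoxycyclohex-2-en-1-one | O=C(/C=C/C=C/C1CCCCC1)NC1=CC(=O)[C@H]2O[C@H]2C1(OC)OC
A3 | alternative 2 | (2E,4E)-5-cyclohexyl-N-[2-hydroxy-5-[(1E,3E,5E)-7-[(2-hydroxy-5-oxocyclopent-1-en-1-yl)amino]-7-oxohepta-1,3,5-trien-1-yl]phenyl]penta-2,4-dienamide | O=C(/C=C/C=C/C1CCCCC1)Nc1cc(/C=C/C=C/C=C/C(=O)NC2=C(O)CCC2=O)ccc1O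
A4 | alternative 2 | (4S)-2-[(2E,4E)-5-cyclohexylpenta-2,4-dienamido]-4-hydroxy-4-[(1E,3E,5E)-7-[(2-hydroxy-5-oxocyclopent-1-en-1-yl)amino]-7-oxohepta-1,3,5-trien-1-yl]cyclohexa-2,5-dien-1-one | O=C(/C=C/C=C/C1CCCCC1)NC1=C[C@](O)(/C=C/C=C/C=C/C(=O)NC2=C(O)CCC2=O)C=CC1=O
A5 | alternative 3 | 4-hydroxy-4-[(trimethylsilyl)ethynyl]cyclohexa-2,5-dien-1-one | O=C1C=CC(O)(C#C[Si](C)(C)C)C=C1
A6 | alternative 3 | (4S,5S,6R)-5,6-epoxy-4-hydroxy-4-[(trimethylsilyl)ethynyl]cyclohex-2-en-1-one | O=C1C=C[C@](O)(C#C[Si](C)(C)C)[C@H]2O[C@@H]12
A7 | alternative 3 | (4S,5S,6R)-5,6-epoxy-4-hydroxy-2-iodo-4-[(trimethylsilyl)ethynyl]cyclohex-2-en-1-one | O=C1C(I)=C[C@](O)(C#C[Si](C)(C)C)[C@H]2O[C@@H]12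
A8 | alternative 3 | (2E,4E)-5-cyclohexylpenta-2,4-dienamide | NC(=O)/C=C/C=C/C1CCCCC1
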